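Ring A (the benzene bearing OAc at C1, the C11 chain at C2 and OH at C3, with C4–C6 as CH) is built from two open-chain pieces instead of functionalising a resorcinol. A thermal annulation of parent cyclobutenone with a TIPS ynol ether carrying the C11 alkenyl chain forms the C1–C2 and C3–C4 bonds and closes the ring in one operation. It delivers the 1,2,3-O,C,O pattern with one oxygen free and the other silylated, which later allows a single acetate. The terminal alkene is then converted to an aldehyde and joined to a lithiated phloroglucinol tribenzyl ether; oxidation, silyl-to-acetyl exchange and hydrogenolysis finish the synthesis.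

Key step: step 5

Remark: 1,3,5-tris(benzyloxy)benzene and LiC≡CH·H2NCH2CH2NH2 are taken as catalogue chemicals, and cyclobutenone 9 is assumed to be used at once as a cold solution because the neat compound polymerises.

Step 1
Reactants: 1 11-bromoundec-1-ene; 2 lithium acetylide–ethylenediamine complex
Product: 3 tridec-12-en-1-yne
Conditions: LiC≡CH·H2NCH2CH2NH2 (1.5 equiv), DMSO, 10 °C to rt
Reagents that add atoms: none
Why: SN2 alkylation of a monolithium acetylide by an unhindered primary bromide in a dipolar aprotic solvent should give the terminal alkyne directly, the isolated alkene being inert.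

Step 2
Reactants: 3 tridec-12-en-1-yne
Product: 6 triisopropyl(tridec-12-en-1-yn-1-yloxy)silane, via lithium acetylide 4 (not isolated), via lithium ynolate 5 (not isolated)
Conditions: n-BuLi, THF, −78 °C; t-BuOOLi (from t-BuOOH + LiN(SiMe3)2), −78 to 0 °C; then i-Pr3SiOTf, −78 to 0 °C
Reagents that add atoms: lithium tert-butyl peroxide, [Li+].CC(C)(C)O[O-]; triisopropylsilyl trifluoromethanesulfonate, CC(C)[Si](C(C)C)(C(C)C)OS(=O)(=O)C(F)(F)F
Why: Oxidation of a lithium acetylide by a lithium alkyl peroxide (oxygen transfer from the O–O bond to the carbanion) gives the ynolate, which the bulky silyl triflate should silylate on oxygen to the ynol silyl ether, while the non-activated alkene does not react with the nucleophilic peroxide.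

Step 3
Reactants: 7 3-oxocyclobutane-1-carboxylic acid
Product: 8 3-bromocyclobutan-1-one
Conditions: HgO, Br2, MgSO4, CH2Cl2, reflux
Reagents that add atoms: bromine, BrBr
Why: Hunsdiecker-type bromodecarboxylation (Cristol–Firth variant) proceeds through the acyl hypobromite and a cyclobutyl radical and leaves the ketone untouched.

Step 4
Reactants: 8 3-bromocyclobutan-1-one
Product: 9 cyclobut-2-en-1-one
Conditions: n-Bu3N, neat, rt, vacuum transfer into a −78 °C trap
Reagents that add atoms: none
Why: E1cB-type dehydrobromination of a β-bromo ketone by a tertiary amine, with the volatile enone removed continuously from the base so that it does not polymerise.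

Step 5
Reactants: 9 cyclobut-2-en-1-one; 6 triisopropyl(tridec-12-en-1-yn-1-yloxy)silane
Product: 14 3-[(triisopropylsilyl)oxy]-2-(undec-10-en-1-yl)phenol, via vinylketene 10 (not isolated), via vinylcyclobutenone adduct 11 (not isolated), via dienylketene 12 (not isolated), via cyclohexadienone tautomer 13 (not isolated)
Conditions: 6 (1.3 equiv), toluene, 80 °C, slow addition of 9 in toluene; then 110 °C
Reagents that add atoms: none
Why: Danheiser benzannulation: on heating, 9 undergoes 4π-electrocyclic opening to vinylketene 10, whose carbonyl carbon is attacked by the chain-bearing carbon of the electron-rich ynol ether 6 in a regiospecific (2+2) cycloaddition that gives 4-vinylcyclobutenone 11. Reversible 4π opening of 11 gives dienylketene 12, and ring A is closed by a thermally allowed disrotatory 6π-electrocyclisation between the ketene carbon and the vinyl terminus, after which dienone 13 tautomerises irreversibly to phenol 14; every atom of 6 and 9 is retained. The closest known reaction type is the thermal aromatic annulation of cyclobutenones with trialkylsilyloxyalkynes to resorcinol monosilyl ethers. No stereocentre is present in 14, the one in 11 being erased on ring opening. The step needs regioselectivity (chain between the two oxygens, one oxygen free and one silylated), which the polarisation of the O–C≡C unit secures. It also needs chemoselectivity of the ketene for the ynol ether over the remote monosubstituted alkene, the hindered product phenol and a second molecule of 9, secured by the much higher nucleophilicity of the siloxyalkyne, its excess and the low stationary concentration of 9.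

Step 6
Reactants: 14 3-[(triisopropylsilyl)oxy]-2-(undec-10-en-1-yl)phenol
Product: 15 [3-(benzyloxy)-2-(undec-10-en-1-yl)phenoxy]triisopropylsilane
Conditions: BnBr, K2CO3, Bu4NI (cat.), acetone, 50 °C
Reagents that add atoms: benzyl bromide, BrCc1ccccc1
Why: Williamson O-alkylation of the phenoxide; the hindered aryl TIPS ether should be stable to anhydrous carbonate.

Step 7
Reactants: 15 [3-(benzyloxy)-2-(undec-10-en-1-yl)phenoxy]triisopropylsilane
Product: 17 11-{2-(benzyloxy)-6-[(triisopropylsilyl)oxy]phenyl}undecan-1-ol, via alkylborane 16 (not isolated)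
Conditions: 9-borabicyclo[3.3.1]nonane, THF, 0 °C to rt; then NaBO3·4H2O, H2O, rt
Reagents that add atoms: sodium perborate tetrahydrate, [Na+].[Na+].O[B-]1(O)OO[B-](O)(O)OO1
Why: Anti-Markovnikov hydroboration of the monosubstituted alkene by the bulky dialkylborane, then oxidation of the C–B bond, with perborate chosen as an oxidant mild enough to spare the aryl silyl ether.

Step 8
Reactants: 17 11-{2-(benzyloxy)-6-[(triisopropylsilyl)oxy]phenyl}undecan-1-ol
Product: 18 11-{2-(benzyloxy)-6-[(triisopropylsilyl)oxy]phenyl}undecanal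
Conditions: Dess–Martin periodinane, NaHCO3, CH2Cl2, 0 °C to rt
Reagents that add atoms: none
Why: Dess–Martin oxidation of a primary alcohol stops at the aldehyde under buffered, near-neutral conditions that both aryl ethers tolerate.

Step 9
Reactants: 19 1,3,5-tris(benzyloxy)benzene
Product: 20 2-bromo-1,3,5-tris(benzyloxy)benzene
Conditions: N-bromosuccinimide (1.0 equiv), CH2Cl2, −78 to 0 °C
Reagents that add atoms: N-bromosuccinimide, O=C1CCC(=O)N1Br
Why: Electrophilic aromatic bromination of a strongly activated arene; one equivalent at low temperature should give monobromination at one of three equivalent positions.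

Step 10
Reactants: 18 11-{2-(benzyloxy)-6-[(triisopropylsilyl)oxy]phenyl}undecanal; 20 2-bromo-1,3,5-tris(benzyloxy)benzene
Product: 22 11-{2-(benzyloxy)-6-[(triisopropylsilyl)oxy]phenyl}-1-[2,4,6-tris(benzyloxy)phenyl]undecan-1-ol (racemic), via aryllithium 21 (not isolated)
Conditions: 20 (1.3 equiv), n-BuLi (1.25 equiv), THF, −78 °C; then 18, −78 to −40 °C; H2O
Reagents that add atoms: none
Why: Bromine–lithium exchange at −78 °C is faster than benzylic deprotonation of the benzyl ethers, and the resulting aryllithium undergoes 1,2-addition to the aldehyde; the carbinol centre forms racemic and is removed in step 11.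

Step 11
Reactants: 22 11-{2-(benzyloxy)-6-[(triisopropylsilyl)oxy]phenyl}-1-[2,4,6-tris(benzyloxy)phenyl]undecan-1-ol
Product: 23 11-{2-(benzyloxy)-6-[(triisopropylsilyl)oxy]phenyl}-1-[2,4,6-tris(benzyloxy)phenyl]undecan-1-one
Conditions: Dess–Martin periodinane, NaHCO3, CH2Cl2, rt
Reagents that add atoms: none
Why: Dess–Martin oxidation of a secondary benzylic alcohol, buffered with hydrogencarbonate so that the electron-rich benzylic position is not ionised by acid.

Step 12
Reactants: 23 11-{2-(benzyloxy)-6-[(triisopropylsilyl)oxy]phenyl}-1-[2,4,6-tris(benzyloxy)phenyl]undecan-1-one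
Product: 25 3-(benzyloxy)-2-{11-oxo-11-[2,4,6-tris(benzyloxy)phenyl]undecyl}phenyl acetate, via tetrabutylammonium phenoxide 24 (not isolated)
Conditions: Bu4NF (1.1 equiv), THF, 0 °C; then Ac2O (3 equiv), 4-(dimethylamino)pyridine (cat.), 0 °C to rt
Reagents that add atoms: acetic anhydride, CC(=O)OC(C)=O
Why: Fluoride-induced cleavage of the aryl Si–O bond gives the phenoxide, which is acylated in the same flask under nucleophilic catalysis, while benzyl ethers and the hindered ketone are unaffected.

Step 13
Reactants: 25 3-(benzyloxy)-2-{11-oxo-11-[2,4,6-tris(benzyloxy)phenyl]undecyl}phenyl acetate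
Product: 26 3-hydroxy-2-[11-oxo-11-(2,4,6-trihydroxyphenyl)undecyl]phenyl acetate
Conditions: H2 (1 atm), 10% Pd/C, EtOAc, rt
Reagents that add atoms: none
Why: Catalytic hydrogenolysis of the four benzyl ethers in a neutral, non-nucleophilic solvent should preserve the aryl acetate, and the electron-rich, hydrogen-bonded aryl ketone resists reduction.

Compound list
1 | 11-bromoundec-1-ene | C=CCCCCCCCCCBr | starting material
2 | lithium acetylide–ethylenediamine complex | [Li]C#C.NCCN | starting material
3 | tridec-12-en-1-yne | C#CCCCCCCCCCC=C | intermediate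
4 | lithium tridec-12-en-1-yn-1-ide (not isolated) | [Li]C#CCCCCCCCCCC=C | intermediate
5 | lithium tridec-12-en-1-yn-1-olate (not isolated) | [Li]OC#CCCCCCCCCCC=C | intermediate
6 | triisopropyl(tridec-12-en-1-yn-1-yloxy)silane | C=CCCCCCCCCCC#CO[Si](C(C)C)(C(C)C)C(C)C | intermediate
7 | 3-oxocyclobutane-1-carboxylic acid | O=C1CC(C(=O)O)C1 | starting material
8 | 3-bromocyclobutan-1-one | O=C1CC(Br)C1 | intermediate
9 | cyclobut-2-en-1-one | O=C1C=CC1 | intermediate
10 | buta-1,3-dien-1-one (vinylketene, not isolated) | C=CC=C=O | intermediate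
11 | 3-[(triisopropylsilyl)oxy]-2-(undec-10-en-1-yl)-4-vinylcyclobut-2-en-1-one (racemic, not isolated) | O=C1C(CCCCCCCCCC=C)=C(O[Si](C(C)C)(C(C)C)C(C)C)C1C=C | intermediate
12 | (3E)-3-[(triisopropylsilyl)oxy]-2-(undec-10-en-1-yl)hexa-1,3,5-trien-1-one (dienylketene, not isolated) | O=C=C(CCCCCCCCCC=C)\C(O[Si](C(C)C)(C(C)C)C(C)C)=C/C=C | intermediate
13 | 3-[(triisopropylsilyl)oxy]-2-(undec-10-en-1-yl)cyclohexa-2,4-dien-1-one (not isolated) | O=C1CC=CC(O[Si](C(C)C)(C(C)C)C(C)C)=C1CCCCCCCCCC=C | intermediate
14 | 3-[(triisopropylsilyl)oxy]-2-(undec-10-en-1-yl)phenol | Oc1cccc(O[Si](C(C)C)(C(C)C)C(C)C)c1CCCCCCCCCC=C | intermediate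
15 | [3-(benzyloxy)-2-(undec-10-en-1-yl)phenoxy]triisopropylsilane | C=CCCCCCCCCCc1c(OCc2ccccc2)cccc1O[Si](C(C)C)(C(C)C)C(C)C | intermediate
16 | 9-(11-{2-(benzyloxy)-6-[(triisopropylsilyl)oxy]phenyl}undecyl)-9-borabicyclo[3.3.1]nonane (not isolated) | B1(CCCCCCCCCCCc2c(OCc3ccccc3)cccc2O[Si](C(C)C)(C(C)C)C(C)C)C2CCCC1CCC2 | intermediate
17 | 11-{2-(benzyloxy)-6-[(triisopropylsilyl)oxy]phenyl}undecan-1-ol | OCCCCCCCCCCCc1c(OCc2ccccc2)cccc1O[Si](C(C)C)(C(C)C)C(C)C | intermediate
18 | 11-{2-(benzyloxy)-6-[(triisopropylsilyl)oxy]phenyl}undecanal | O=CCCCCCCCCCCc1c(OCc2ccccc2)cccc1O[Si](C(C)C)(C(C)C)C(C)C | intermediate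
19 | 1,3,5-tris(benzyloxy)benzene | C(Oc1cc(OCc2ccccc2)cc(OCc2ccccc2)c1)c1ccccc1 | starting material
20 | 2-bromo-1,3,5-tris(benzyloxy)benzene | Brc1c(OCc2ccccc2)cc(OCc2ccccc2)cc1OCc1ccccc1 | intermediate
21 | [2,4,6-tris(benzyloxy)phenyl]lithium (not isolated) | [Li]c1c(OCc2ccccc2)cc(OCc2ccccc2)cc1OCc1ccccc1 | intermediate
22 | 11-{2-(benzyloxy)-6-[(triisopropylsilyl)oxy]phenyl}-1-[2,4,6-tris(benzyloxy)phenyl]undecan-1-ol (racemic) | OC(CCCCCCCCCCc1c(OCc2ccccc2)cccc1O[Si](C(C)C)(C(C)C)C(C)C)c1c(OCc2ccccc2)cc(OCc2ccccc2)cc1OCc1ccccc1 | intermediate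
23 | 11-{2-(benzyloxy)-6-[(triisopropylsilyl)oxy]phenyl}-1-[2,4,6-tris(benzyloxy)phenyl]undecan-1-one | O=C(CCCCCCCCCCc1c(OCc2ccccc2)cccc1O[Si](C(C)C)(C(C)C)C(C)C)c1c(OCc2ccccc2)cc(OCc2ccccc2)cc1OCc1ccccc1 | intermediate
24 | tetrabutylammonium 3-(benzyloxy)-2-{11-oxo-11-[2,4,6-tris(benzyloxy)phenyl]undecyl}phenolate (not isolated) | CCCC[N+](CCCC)(CCCC)CCCC.[O-]c1cccc(OCc2ccccc2)c1CCCCCCCCCCC(=O)c1c(OCc2ccccc2)cc(OCc2ccccc2)cc1OCc1ccccc1 | intermediate
25 | 3-(benzyloxy)-2-{11-oxo-11-[2,4,6-tris(benzyloxy)phenyl]undecyl}phenyl acetate | CC(=O)Oc1cccc(OCc2ccccc2)c1CCCCCCCCCCC(=O)c1c(OCc2ccccc2)cc(OCc2ccccc2)cc1OCc1ccccc1 | intermediate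
26 | 3-hydroxy-2-[11-oxo-11-(2,4,6-trihydroxyphenyl)undecyl]phenyl acetate | CC(=O)Oc1cccc(O)c1CCCCCCCCCCC(=O)c1c(O)cc(O)cc1O | target

Total step count: 13.
Longest linear sequence: 10 steps (steps 1, 2, 5, 6, 7, 8, 10, 11, 12, 13 from 11-bromoundec-1-ene; the branch from acid 7 through steps 3 and 4 is equally long).

Steps most likely to fail

1. Step 5. Oligomerisation of the parent cyclobutenone, or capture of the vinylketene by a second molecule of enone, may outrun ring opening and trapping by the ynol ether; hydrolytic loss of the ynol ether is a second failure mode. The fallback gives up ring construction and alkylates a preformed resorcinol; it sets out from bromide 1 and comes back at phenol 14. Commercial 1,3-bis(methoxymethoxy)benzene would be lithiated between its two oxygens (n-BuLi, THF, 0 °C) to [2,6-bis(methoxymethoxy)phenyl]lithium F1, which would be alkylated with 1 to give 1,3-bis(methoxymethoxy)-2-(undec-10-en-1-yl)benzene F2. HCl in MeOH would remove both acetals to give 2-(undec-10-en-1-yl)benzene-1,3-diol F3. Monosilylation with one equivalent of i-Pr3SiCl and imidazole in DMF should then give 14 after separation from the diol and the bis-silyl ether, both of which can be recycled.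

2. Step 2. Oxygen transfer to the acetylide may be incomplete, the ynolate may be silylated on carbon or dimerise as a ketene, and the ynol ether may be lost by hydrolysis during purification. The fallback generates the same ynolate by Kowalski ester homologation; it sets out from bromide 1 and comes back at ynolate 5. Bromide 1 would be converted with Mg in THF to undec-10-en-1-ylmagnesium bromide F4, which would be added to excess ethyl chloroformate at −78 °C to give ethyl dodec-11-enoate F5. Addition of LiCHBr2 (from CH2Br2 and lithium 2,2,6,6-tetramethylpiperidide, THF, −78 °C) with loss of ethoxide would give lithium 1,1-dibromotrideca-1,12-dien-2-olate F6. n-BuLi would then effect bromine–lithium exchange, and 1,2-shift of the alkyl group with loss of bromide should deliver 5, which is silylated with i-Pr3SiOTf as in step 2 to give 6.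

3. Step 10. The hindered, basic aryllithium may enolise the aldehyde instead of adding, and metalation at a benzylic CH2 with rearrangement of a benzyl ether may compete during the exchange. The fallback replaces the aryl anion by electrophilic aromatic acylation; it sets out from aldehyde 18 and comes back at ketone 23, so that step 11 is no longer needed. Pinnick oxidation of 18 (NaClO2, NaH2PO4, 2-methylbut-2-ene, t-BuOH/H2O) would give 11-{2-(benzyloxy)-6-[(triisopropylsilyl)oxy]phenyl}undecanoic acid F7. Trifluoroacetic anhydride in CH2Cl2 at 0 °C would convert F7 into 11-{2-(benzyloxy)-6-[(triisopropylsilyl)oxy]phenyl}undecanoic trifluoroacetic anhydride F8, not isolated, which should acylate the far more nucleophilic 1,3,5-tris(benzyloxy)benzene 19 (used in excess) in a Friedel–Crafts reaction to give 23.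

Further compounds
F1 | step 5 | [2,6-bis(methoxymethoxy)phenyl]lithium | [Li]c1c(OCOC)cccc1OCOC
F2 | step 5 | 1,3-bis(methoxymethoxy)-2-(undec-10-en-1-yl)benzene | C=CCCCCCCCCCc1c(OCOC)cccc1OCOC
F3 | step 5 | 2-(undec-10-en-1-yl)benzene-1,3-diol | C=CCCCCCCCCCc1c(O)cccc1O
F4 | step 2 | undec-10-en-1-ylmagnesium bromide | C=CCCCCCCCCC[Mg]Br
F5 | step 2 | ethyl dodec-11-enoate | C=CCCCCCCCCCC(=O)OCC
F6 | step 2 | lithium 1,1-dibromotrideca-1,12-dien-2-olate | [Li]OC(CCCCCCCCCC=C)=C(Br)Br
F7 | step 10 | 11-{2-(benzyloxy)-6-[(triisopropylsilyl)oxy]phenyl}undecanoic acid | OC(=O)CCCCCCCCCCc1c(OCc2ccccc2)cccc1O[Si](C(C)C)(C(C)C)C(C)C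
F8 | step 10 | 11-{2-(benzyloxy)-6-[(triisopropylsilyl)oxy]phenyl}undecanoic trifluoroacetic anhydride | O=C(CCCCCCCCCCc1c(OCc2ccccc2)cccc1O[Si](C(C)C)(C(C)C)C(C)C)OC(=O)C(F)(F)F
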